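**Retrosynthetic overview**
1. Numbering: quinone C1(=O) lies between C2(CH3) and C6(chain), C3–H, C4(=O), C5–H; chain carbons C1′–C16′ are counted from the ring. Target ⇐ acetonide hydrolysis ⇐ quinone ⇐ Ag2O oxidation of a hydroquinone; the temporary 1,3-dioxane is closed first, the six-membered carbocycle last.
2. Hydroquinone ⇐ a 4-hydroxy-3-methylcyclobutenone that carries the whole chain on a 1,1-disubstituted vinyl group. Strain-release 4π opening followed by 6π closure makes the C4–C5 bond, the bond between the carbonyl carbon flanked by two ring CH and the ring CH next to chain-bearing C6.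
3. Enabling feature: C5 bears H and C6 bears C1′H2, so C5–C6–C1′ is a 2-substituted propen-2-yl unit with C5 as its =CH2, while O=C4–C3H=C2(CH3)–C1=O is exactly the carbon set of 3-methylcyclobutenedione. The para relation of the two ring oxygens is what a 4-hydroxycyclobutenone delivers.
4. Cyclobutenone ⇐ 2-lithio-1,4-diene (from the 2-bromoallyl chain end) + 3-methylcyclobut-3-ene-1,2-dione (from diisopropyl squarate).
5. Chain ⇐ farnesyl bromide + TIPS-acetylene; terminal alkene → alkyne; Weinreb ynone; Noyori transfer hydrogenation sets the (R)-carbinol C12′; trans-hydrostannation, methoxycarbonylation and reduction set the E C10′=C11′ alkene with its CH2OH.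

Key step: step 17

Remark: the stereocentres of 5, 6, 13, 24, 25, F1, F3, F4, F5 and the ring carbinol carbon of 28 are formed without control. All are destroyed in later steps, so their SMILES carry no configuration at these centres.

**Step 1**
Reactants: 1 ethynyltriisopropylsilane (TIPS-acetylene); 2 (2E,6E)-farnesyl bromide
Product: 4 triisopropyl[(4E,8E)-5,9,13-trimethyltetradeca-4,8,12-trien-1-yn-1-yl]silane, via alkynylmagnesium bromide 3 (not isolated)
Conditions: EtMgBr, THF, 0 → 50 °C; then CuCl (10 mol %), 2, THF, 50 °C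
Reagents that add atoms: none
Why: Copper-catalysed coupling of an alkynyl Grignard reagent with a primary allylic bromide should proceed by SN2 substitution at the CH2Br carbon with retention of the E alkene, and the bulky silyl group masks this alkyne until step 12.

**Step 2**
Reactants: 4 triisopropyl[(4E,8E)-5,9,13-trimethyltetradeca-4,8,12-trien-1-yn-1-yl]silane
Product: 6 {(4E,8E)-11-(3,3-dimethyloxiran-2-yl)-5,9-dimethylundeca-4,8-dien-1-yn-1-yl}triisopropylsilane (racemic), via bromohydrin 5 (not isolated)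
Conditions: NBS, THF/H2O, 0 °C; then K2CO3, MeOH, rt
Reagents that add atoms: water, O
Why: Terminal-selective bromohydrin formation of a polyprenyl chain in aqueous THF (the coiled chain exposes the terminal trisubstituted alkene) followed by Williamson-type epoxide closure should give the terminal epoxide, with the hindered silylalkyne inert to NBS.

**Step 3**
Reactants: 6 {(4E,8E)-11-(3,3-dimethyloxiran-2-yl)-5,9-dimethylundeca-4,8-dien-1-yn-1-yl}triisopropylsilane
Product: 7 (4E,8E)-4,8-dimethyl-12-(triisopropylsilyl)dodeca-4,8-dien-11-ynal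
Conditions: H5IO6, THF/Et2O, 0 °C
Reagents that add atoms: none
Why: Periodic acid opens the trisubstituted epoxide to the glycol and cleaves it (Malaprade-type glycol cleavage) to the aldehyde and acetone without touching the alkenes or the alkyne.

**Step 4**
Reactants: 7 (4E,8E)-4,8-dimethyl-12-(triisopropylsilyl)dodeca-4,8-dien-11-ynal
Product: 8 triisopropyl[(4E,8E)-5,9-dimethyltrideca-4,8-dien-1,12-diyn-1-yl]silane
Conditions: dimethyl (1-diazo-2-oxopropyl)phosphonate, K2CO3, MeOH, 0 °C → rt
Reagents that add atoms: dimethyl (1-diazo-2-oxopropyl)phosphonate, CC(=O)C(=[N+]=[N-])P(=O)(OC)OC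
Why: The Ohira–Bestmann modification of the Seyferth–Gilbert homologation converts the enolisable aldehyde into the terminal alkyne under mild carbonate conditions that leave the triisopropylsilyl alkyne intact.

**Step 5**
Reactants: 9 4-methylpent-3-enoic acid
Product: 11 N-methoxy-N,4-dimethylpent-3-enamide, via acyl imidazole 10 (not isolated)
Conditions: CDI, CH2Cl2, 0 °C → rt; then MeNH(OMe)·HCl, rt
Reagents that add atoms: N,O-dimethylhydroxylamine hydrochloride, CNOC.Cl
Why: Carbonyldiimidazole activation and aminolysis (Weinreb amide formation) run under nearly neutral conditions, so the β,γ-alkene should not move into conjugation.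

**Step 6**
Reactants: 8 triisopropyl[(4E,8E)-5,9-dimethyltrideca-4,8-dien-1,12-diyn-1-yl]silane; 11 N-methoxy-N,4-dimethylpent-3-enamide
Product: 14 (10E,14E)-2,10,14-trimethyl-18-(triisopropylsilyl)octadeca-2,10,14-trien-6,17-diyn-5-one, via lithium acetylide 12 (not isolated), via tetrahedral lithium adduct 13 (not isolated)
Conditions: n-BuLi, THF, −78 °C; then 11, −78 → −20 °C; sat. aq. NH4Cl, 0 °C
Reagents that add atoms: none
Why: In the Weinreb ketone synthesis the chelated tetrahedral adduct collapses only on the cold, weakly acidic quench, so the ynone forms without over-addition and without base-induced conjugation of its β,γ-alkene.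

**Step 7**
Reactants: 14 (10E,14E)-2,10,14-trimethyl-18-(triisopropylsilyl)octadeca-2,10,14-trien-6,17-diyn-5-one
Product: 15 (5R,10E,14E)-2,10,14-trimethyl-18-(triisopropylsilyl)octadeca-2,10,14-trien-6,17-diyn-5-ol
Conditions: Ru[(R,R)-TsNCH(Ph)CH(Ph)NH](p-cymene) (1 mol %), iPrOH, rt
Reagents that add atoms: none
Why: Noyori asymmetric transfer hydrogenation of an alkynyl ketone, run with the preformed amido complex and no added base so that the β,γ-alkene stays out of conjugation; the (R,R)-TsDPEN ligand differentiates the alkynyl π-substituent from the alkyl group and should deliver hydride to the face that gives the (R)-propargylic alcohol, which is C12′ of the target.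

**Step 8**
Reactants: 15 (5R,10E,14E)-2,10,14-trimethyl-18-(triisopropylsilyl)octadeca-2,10,14-trien-6,17-diyn-5-ol
Product: 16 (5R,6Z,10E,14E)-2,10,14-trimethyl-6-(tributylstannyl)-18-(triisopropylsilyl)octadeca-2,6,10,14-tetraen-17-yn-5-ol
Conditions: [Cp*RuCl]4 (1.5 mol %), Bu3SnH (slow addition), CH2Cl2, rt
Reagents that add atoms: tributyltin hydride, CCCC[SnH](CCCC)CCCC
Why: Hydroxyl-directed ruthenium-catalysed trans-hydrostannation places tin on the alkyne carbon next to the carbinol and hydrogen trans to it (hydrogen bond from OH to the chloride ligand), which fixes the later C10′=C11′ geometry, while the remote silyl-capped alkyne has no directing group and is shielded.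

**Step 9**
Reactants: 16 (5R,6Z,10E,14E)-2,10,14-trimethyl-6-(tributylstannyl)-18-(triisopropylsilyl)octadeca-2,6,10,14-tetraen-17-yn-5-ol
Product: 17 methyl (2Z,6E,10E)-2-[(1R)-1-hydroxy-4-methylpent-3-en-1-yl]-6,10-dimethyl-14-(triisopropylsilyl)tetradeca-2,6,10-trien-13-ynoate
Conditions: Pd(OAc)2 (5 mol %), Ph3As (10 mol %), 1,4-benzoquinone, CF3CO2H (cat.), CO (1 atm), MeOH, rt
Reagents that add atoms: carbon monoxide, [C-]#[O+]; methanol, CO
Why: Palladium-catalysed oxidative methoxycarbonylation of an alkenylstannane (Stille-type transmetalation, CO insertion, methanolysis, reoxidation by benzoquinone) replaces tin by CO2Me with retention of alkene geometry and tolerates the free allylic alcohol.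

**Step 10**
Reactants: 17 methyl (2Z,6E,10E)-2-[(1R)-1-hydroxy-4-methylpent-3-en-1-yl]-6,10-dimethyl-14-(triisopropylsilyl)tetradeca-2,6,10-trien-13-ynoate
Product: 18 (5R,6E,10E,14E)-6-(hydroxymethyl)-2,10,14-trimethyl-18-(triisopropylsilyl)octadeca-2,6,10,14-tetraen-17-yn-5-ol
Conditions: iBu2AlH (DIBAL-H, 4 equiv), CH2Cl2, −78 → 0 °C; aq. potassium sodium tartrate
Reagents that add atoms: none
Why: DIBAL-H 1,2-reduction of the α,β-unsaturated ester gives the primary allylic alcohol without changing the alkene geometry or the carbinol centre.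

**Step 11**
Reactants: 18 (5R,6E,10E,14E)-6-(hydroxymethyl)-2,10,14-trimethyl-18-(triisopropylsilyl)octadeca-2,6,10,14-tetraen-17-yn-5-ol
Product: 19 (4R,5E)-5-[(4E,8E)-4,8-dimethyl-12-(triisopropylsilyl)dodeca-4,8-dien-11-yn-1-ylidene]-2,2-dimethyl-4-(3-methylbut-2-en-1-yl)-1,3-dioxane
Conditions: 2,2-dimethoxypropane, PPTS (cat.), CH2Cl2, rt
Reagents that add atoms: 2,2-dimethoxypropane, COC(C)(C)OC
Why: Acid-catalysed transacetalisation ties the 1,3-diol into a six-membered isopropylidene acetal that withstands fluoride, aluminium hydride, organolithium and heat in the following steps.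

**Step 12**
Reactants: 19 (4R,5E)-5-[(4E,8E)-4,8-dimethyl-12-(triisopropylsilyl)dodeca-4,8-dien-11-yn-1-ylidene]-2,2-dimethyl-4-(3-methylbut-2-en-1-yl)-1,3-dioxane
Product: 20 (4R,5E)-5-[(4E,8E)-4,8-dimethyldodeca-4,8-dien-11-yn-1-ylidene]-2,2-dimethyl-4-(3-methylbut-2-en-1-yl)-1,3-dioxane
Conditions: Bu4NF (TBAF), THF, 0 °C → rt
Reagents that add atoms: none
Why: Fluoride-induced protodesilylation of the alkynylsilane frees the terminal alkyne while the acetal is inert to fluoride.

**Step 13**
Reactants: 20 (4R,5E)-5-[(4E,8E)-4,8-dimethyldodeca-4,8-dien-11-yn-1-ylidene]-2,2-dimethyl-4-(3-methylbut-2-en-1-yl)-1,3-dioxane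
Product: 22 (4R,5E)-5-[(4E,8E)-11-bromo-4,8-dimethyldodeca-4,8,11-trien-1-ylidene]-2,2-dimethyl-4-(3-methylbut-2-en-1-yl)-1,3-dioxane, via alkenylalane 21 (not isolated)
Conditions: Ni(dppp)Cl2 (3 mol %), iBu2AlH (1.3 equiv), THF, 0 → 22 °C; then NBS, 0 °C
Reagents that add atoms: N-bromosuccinimide, O=C1CCC(=O)N1Br
Why: Nickel-catalysed hydroalumination of a terminal alkyne with the bidentate dppp ligand places aluminium on the internal carbon (α-selective), and bromination of the C–Al bond with NBS then gives the 2-bromo-1-alkene.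

**Step 14**
Reactants: 23 diisopropyl squarate (3,4-diisopropoxycyclobut-3-ene-1,2-dione)
Product: 24 4-hydroxy-2,3-diisopropoxy-4-methylcyclobut-2-en-1-one (racemic)
Conditions: MeLi, THF, −78 °C; sat. aq. NH4Cl
Reagents that add atoms: methyllithium, [Li]C
Why: 1,2-Addition of an organolithium to one carbonyl of a squarate ester stops cleanly at the mono-adduct at −78 °C because the resulting alkoxide deactivates the remaining vinylogous ester carbonyl.

**Step 15**
Reactants: 24 4-hydroxy-2,3-diisopropoxy-4-methylcyclobut-2-en-1-one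
Product: 26 3-methylcyclobut-3-ene-1,2-dione, via cyclobutenediol 25 (not isolated)
Conditions: LiAlH(OtBu)3, THF, 0 °C; then conc. HCl, CH2Cl2, rt
Reagents that add atoms: water, O
Why: Hydride reduction of the remaining carbonyl followed by acid hydrolysis, in which each carbinol ionises to an isopropoxy-stabilised cyclobutenyl cation that is hydrolysed with allylic transposition, is the established squarate route to monosubstituted cyclobutenediones.

**Step 16**
Reactants: 22 (4R,5E)-5-[(4E,8E)-11-bromo-4,8-dimethyldodeca-4,8,11-trien-1-ylidene]-2,2-dimethyl-4-(3-methylbut-2-en-1-yl)-1,3-dioxane; 26 3-methylcyclobut-3-ene-1,2-dione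
Product: 28 4-hydroxy-3-methyl-4-{(4E,8E)-12-[(4R,5E)-2,2-dimethyl-4-(3-methylbut-2-en-1-yl)-1,3-dioxan-5-ylidene]-5,9-dimethyldodeca-1,4,8-trien-2-yl}cyclobut-2-en-1-one (both epimers at the ring carbinol carbon), via alkenyllithium 27 (not isolated)
Conditions: t-BuLi (2 equiv), Et2O, −78 °C; then cannulated into 26, THF, −78 °C; sat. aq. NH4Cl
Reagents that add atoms: none
Why: Lithium–bromine exchange and 1,2-addition of the alkenyllithium to the cyclobutenedione should occur at the cross-conjugated carbonyl attached to the methyl-bearing carbon, because the other carbonyl is the terminus of a β-methyl enone and is deactivated; this places the carbinol next to C–CH3 as the ring pattern requires, and the uncontrolled carbinol centre is erased in step 17.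

**Step 17**
Reactants: 28 4-hydroxy-3-methyl-4-{(4E,8E)-12-[(4R,5E)-2,2-dimethyl-4-(3-methylbut-2-en-1-yl)-1,3-dioxan-5-ylidene]-5,9-dimethyldodeca-1,4,8-trien-2-yl}cyclobut-2-en-1-one
Product: 31 2-{(2E,6E)-10-[(4R,5E)-2,2-dimethyl-4-(3-methylbut-2-en-1-yl)-1,3-dioxan-5-ylidene]-3,7-dimethyldeca-2,6-dien-1-yl}-6-methylbenzene-1,4-diol, via dienylketene 29 (not isolated), via cyclohexadienone 30 (not isolated)
Conditions: p-xylene (degassed, 0.01 M), 138 °C, Ar
Reagents that add atoms: none
Why: Heating opens the strained four-membered ring of 28 by conrotatory 4π electrocyclic ring opening of the bond between the carbonyl and carbinol carbons, the donor hydroxyl rotating outward so that the alkenyl substituent turns inward and lies cis to the ketene in 29. The ketene carbon then bonds to the terminal CH2 of the alkenyl group in a thermal disrotatory 6π electrocyclisation, which closes the six-membered carbocycle (the only ring made here) as cyclohexa-2,4-dienone 30, and enolisation aromatises 30 to hydroquinone 31. The closest known reaction type is the thermal ring expansion of 4-alkenyl- and 4-aryl-4-hydroxycyclobutenones to hydroquinones, driven by release of cyclobutenone strain and by aromatisation. No stereocentre is created: the uncontrolled carbinol centre of 28 disappears, and the chain stereocentre and alkene geometries are remote and not involved. The step needs torquoselectivity (hydroxyl outward, otherwise the OH would add to the ketene to give a butenolide), which the donor OH secures, and regiochemistry, which is fixed by the connectivity of 28: the carbinol carbon becomes C1 between C–CH3 and C–chain, and the ketene carbon becomes C4 between two ring CH.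

**Step 18**
Reactants: 31 2-{(2E,6E)-10-[(4R,5E)-2,2-dimethyl-4-(3-methylbut-2-en-1-yl)-1,3-dioxan-5-ylidene]-3,7-dimethyldeca-2,6-dien-1-yl}-6-methylbenzene-1,4-diol
Product: 32 2-{(2E,6E)-10-[(4R,5E)-2,2-dimethyl-4-(3-methylbut-2-en-1-yl)-1,3-dioxan-5-ylidene]-3,7-dimethyldeca-2,6-dien-1-yl}-6-methylcyclohexa-2,5-diene-1,4-dione
Conditions: Ag2O, MgSO4, Et2O, rt
Reagents that add atoms: none
Why: Oxidation of a hydroquinone to the para-benzoquinone with Ag2O is neutral and fast and should leave the acetal and the trisubstituted alkenes untouched.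

**Step 19**
Reactants: 32 2-{(2E,6E)-10-[(4R,5E)-2,2-dimethyl-4-(3-methylbut-2-en-1-yl)-1,3-dioxan-5-ylidene]-3,7-dimethyldeca-2,6-dien-1-yl}-6-methylcyclohexa-2,5-diene-1,4-dione
Product: 33 2-[(2E,6E,10E,12R)-12-hydroxy-11-(hydroxymethyl)-3,7,15-trimethylhexadeca-2,6,10,14-tetraen-1-yl]-6-methylcyclohexa-2,5-diene-1,4-dione (CNP0201434.1)
Conditions: AcOH/THF/H2O (3:1:1), 35 °C
Reagents that add atoms: none
Why: Mild acid-catalysed acetal hydrolysis releases the 1,3-diol under conditions that the quinone tolerates and that are too weak to ionise the allylic alcohols, so the (R)-centre and the E alkene are retained.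

**Compound list**
1 | ethynyltriisopropylsilane | C#C[Si](C(C)C)(C(C)C)C(C)C | starting material
2 | (2E,6E)-farnesyl bromide, (2E,6E)-1-bromo-3,7,11-trimethyldodeca-2,6,10-triene | CC(C)=CCC/C(C)=C/CC/C(C)=C/CBr | starting material
3 | [(triisopropylsilyl)ethynyl]magnesium bromide | Br[Mg]C#C[Si](C(C)C)(C(C)C)C(C)C | intermediate
4 | triisopropyl[(4E,8E)-5,9,13-trimethyltetradeca-4,8,12-trien-1-yn-1-yl]silane | CC(C)=CCC/C(C)=C/CC/C(C)=C/CC#C[Si](C(C)C)(C(C)C)C(C)C | intermediate
5 | (6E,10E)-3-bromo-2,6,10-trimethyl-14-(triisopropylsilyl)tetradeca-6,10-dien-13-yn-2-ol (racemic bromohydrin) | CC(C)(O)C(Br)CC/C(C)=C/CC/C(C)=C/CC#C[Si](C(C)C)(C(C)C)C(C)C | intermediate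
6 | {(4E,8E)-11-(3,3-dimethyloxiran-2-yl)-5,9-dimethylundeca-4,8-dien-1-yn-1-yl}triisopropylsilane (racemic) | CC1(C)OC1CC/C(C)=C/CC/C(C)=C/CC#C[Si](C(C)C)(C(C)C)C(C)C | intermediate
7 | (4E,8E)-4,8-dimethyl-12-(triisopropylsilyl)dodeca-4,8-dien-11-ynal | O=CCC/C(C)=C/CC/C(C)=C/CC#C[Si](C(C)C)(C(C)C)C(C)C | intermediate
8 | triisopropyl[(4E,8E)-5,9-dimethyltrideca-4,8-dien-1,12-diyn-1-yl]silane | C#CCC/C(C)=C/CC/C(C)=C/CC#C[Si](C(C)C)(C(C)C)C(C)C | intermediate
9 | 4-methylpent-3-enoic acid | CC(C)=CCC(=O)O | starting material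
10 | 1-(1H-imidazol-1-yl)-4-methylpent-3-en-1-one (acyl imidazole) | CC(C)=CCC(=O)n1ccnc1 | intermediate
11 | N-methoxy-N,4-dimethylpent-3-enamide | CC(C)=CCC(=O)N(C)OC | intermediate
12 | lithium acetylide of 8 (Li on the free alkyne terminus) | [Li]C#CCC/C(C)=C/CC/C(C)=C/CC#C[Si](C(C)C)(C(C)C)C(C)C | intermediate
13 | lithium alkoxide of the N-methoxy-N-methyl hemiaminal formed from 12 and 11 | CC(C)=CCC(O[Li])(N(C)OC)C#CCC/C(C)=C/CC/C(C)=C/CC#C[Si](C(C)C)(C(C)C)C(C)C | intermediate
14 | (10E,14E)-2,10,14-trimethyl-18-(triisopropylsilyl)octadeca-2,10,14-trien-6,17-diyn-5-one | CC(C)=CCC(=O)C#CCC/C(C)=C/CC/C(C)=C/CC#C[Si](C(C)C)(C(C)C)C(C)C | intermediate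
15 | (5R,10E,14E)-2,10,14-trimethyl-18-(triisopropylsilyl)octadeca-2,10,14-trien-6,17-diyn-5-ol | CC(C)=CC[C@@H](O)C#CCC/C(C)=C/CC/C(C)=C/CC#C[Si](C(C)C)(C(C)C)C(C)C | intermediate
16 | (5R,6Z,10E,14E)-2,10,14-trimethyl-6-(tributylstannyl)-18-(triisopropylsilyl)octadeca-2,6,10,14-tetraen-17-yn-5-ol | CC(C)=CC[C@@H](O)/C(=C/CC/C(C)=C/CC/C(C)=C/CC#C[Si](C(C)C)(C(C)C)C(C)C)[Sn](CCCC)(CCCC)CCCC | intermediate
17 | methyl (2Z,6E,10E)-2-[(1R)-1-hydroxy-4-methylpent-3-en-1-yl]-6,10-dimethyl-14-(triisopropylsilyl)tetradeca-2,6,10-trien-13-ynoate | CC(C)=CC[C@@H](O)/C(=C/CC/C(C)=C/CC/C(C)=C/CC#C[Si](C(C)C)(C(C)C)C(C)C)C(=O)OC | intermediate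
18 | (5R,6E,10E,14E)-6-(hydroxymethyl)-2,10,14-trimethyl-18-(triisopropylsilyl)octadeca-2,6,10,14-tetraen-17-yn-5-ol | CC(C)=CC[C@@H](O)/C(=C/CC/C(C)=C/CC/C(C)=C/CC#C[Si](C(C)C)(C(C)C)C(C)C)CO | intermediate
19 | (4R,5E)-5-[(4E,8E)-4,8-dimethyl-12-(triisopropylsilyl)dodeca-4,8-dien-11-yn-1-ylidene]-2,2-dimethyl-4-(3-methylbut-2-en-1-yl)-1,3-dioxane | CC(C)=CC[C@H]1OC(C)(C)OC\C1=C/CC/C(C)=C/CC/C(C)=C/CC#C[Si](C(C)C)(C(C)C)C(C)C | intermediate
20 | (4R,5E)-5-[(4E,8E)-4,8-dimethyldodeca-4,8-dien-11-yn-1-ylidene]-2,2-dimethyl-4-(3-methylbut-2-en-1-yl)-1,3-dioxane | CC(C)=CC[C@H]1OC(C)(C)OC\C1=C/CC/C(C)=C/CC/C(C)=C/CC#C | intermediate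
21 | diisobutyl(alkenyl)alane from 20, aluminium on the internal alkene carbon | CC(C)=CC[C@H]1OC(C)(C)OC\C1=C/CC/C(C)=C/CC/C(C)=C/CC(=C)[Al](CC(C)C)CC(C)C | intermediate
22 | (4R,5E)-5-[(4E,8E)-11-bromo-4,8-dimethyldodeca-4,8,11-trien-1-ylidene]-2,2-dimethyl-4-(3-methylbut-2-en-1-yl)-1,3-dioxane | CC(C)=CC[C@H]1OC(C)(C)OC\C1=C/CC/C(C)=C/CC/C(C)=C/CC(Br)=C | intermediate
23 | diisopropyl squarate, 3,4-diisopropoxycyclobut-3-ene-1,2-dione | CC(C)OC1=C(OC(C)C)C(=O)C1=O | starting material
24 | 4-hydroxy-2,3-diisopropoxy-4-methylcyclobut-2-en-1-one (racemic) | CC(C)OC1=C(OC(C)C)C(C)(O)C1=O | intermediate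
25 | 2,3-diisopropoxy-1-methylcyclobut-2-ene-1,4-diol | CC(C)OC1=C(OC(C)C)C(C)(O)C1O | intermediate
26 | 3-methylcyclobut-3-ene-1,2-dione | CC1=CC(=O)C1=O | intermediate
27 | alkenyllithium from 22 (Li in place of Br) | CC(C)=CC[C@H]1OC(C)(C)OC\C1=C/CC/C(C)=C/CC/C(C)=C/CC(=C)[Li] | intermediate
28 | 4-hydroxy-3-methyl-4-{(4E,8E)-12-[(4R,5E)-2,2-dimethyl-4-(3-methylbut-2-en-1-yl)-1,3-dioxan-5-ylidene]-5,9-dimethyldodeca-1,4,8-trien-2-yl}cyclobut-2-en-1-one (both epimers at the ring carbinol carbon) | CC(C)=CC[C@H]1OC(C)(C)OC\C1=C/CC/C(C)=C/CC/C(C)=C/CC(=C)C2(O)C(C)=CC2=O | intermediate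
29 | dienylketene from 28: O=C=CH–C(CH3)=C(OH)–C(=CH2)–CH2–chain, ketene and alkenyl group cis | CC(C)=CC[C@H]1OC(C)(C)OC\C1=C/CC/C(C)=C/CC/C(C)=C/CC(=C)/C(O)=C(C)\C=C=O | intermediate
30 | 4-hydroxy-3-methyl-5-{(2E,6E)-10-[(4R,5E)-2,2-dimethyl-4-(3-methylbut-2-en-1-yl)-1,3-dioxan-5-ylidene]-3,7-dimethyldeca-2,6-dien-1-yl}cyclohexa-2,4-dien-1-one | CC(C)=CC[C@H]1OC(C)(C)OC\C1=C/CC/C(C)=C/CC/C(C)=C/CC2=C(O)C(C)=CC(=O)C2 | intermediate
31 | 2-{(2E,6E)-10-[(4R,5E)-2,2-dimethyl-4-(3-methylbut-2-en-1-yl)-1,3-dioxan-5-ylidene]-3,7-dimethyldeca-2,6-dien-1-yl}-6-methylbenzene-1,4-diol | CC(C)=CC[C@H]1OC(C)(C)OC\C1=C/CC/C(C)=C/CC/C(C)=C/Cc2cc(O)cc(C)c2O | intermediate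
32 | 2-{(2E,6E)-10-[(4R,5E)-2,2-dimethyl-4-(3-methylbut-2-en-1-yl)-1,3-dioxan-5-ylidene]-3,7-dimethyldeca-2,6-dien-1-yl}-6-methylcyclohexa-2,5-diene-1,4-dione | CC(C)=CC[C@H]1OC(C)(C)OC\C1=C/CC/C(C)=C/CC/C(C)=C/CC2=CC(=O)C=C(C)C2=O | intermediate
33 | 2-[(2E,6E,10E,12R)-12-hydroxy-11-(hydroxymethyl)-3,7,15-trimethylhexadeca-2,6,10,14-tetraen-1-yl]-6-methylcyclohexa-2,5-diene-1,4-dione | CC(C)=CC[C@@H](O)/C(=C/CC/C(C)=C/CC/C(C)=C/CC1=CC(=O)C=C(C)C1=O)CO | target

**Step count and risks**
Total steps: 19 (16 in the main line, 1 for amide 11, 2 for dione 26).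
Longest linear sequence: 16 steps (steps 1–4, 6–13, 16–19).

Most likely to fail:

1. Step 16. The alkenyllithium may attack the wrong carbonyl of 26, add in conjugate fashion or deprotonate the vinylogous methyl group, since a methyl group differentiates the two carbonyls only moderately; attack at the wrong carbonyl would lead in step 17 to the 2,5-disubstituted ring. Fallback, from 23 and 27 back to 28, by a carbonyl transposition of known type: 23 is reduced with LiAlH(OtBu)3 to 4-hydroxy-2,3-diisopropoxycyclobut-2-en-1-one F1, which conc. HCl converts into 3-isopropoxycyclobut-3-ene-1,2-dione F2. Alkenyllithium 27 adds to the carbonyl of F2 attached to the isopropoxy-bearing carbon (the other carbonyl is a vinylogous ester), and a Me3SiCl quench gives the 4-alkenyl-3-isopropoxy-4-(trimethylsilyloxy)cyclobut-2-en-1-one F3. MeLi at −78 °C adds to the remaining carbonyl to give the methyl carbinol F4. (CF3CO)2O with pyridine at −78 °C, followed by aqueous NaHCO3, ionises this carbinol and hydrolyses the enol ether with allylic transposition to the 4-alkenyl-3-methyl-4-(trimethylsilyloxy)cyclobut-2-en-1-one F5. Bu4NF buffered with AcOH removes the silyl group and the route is rejoined at 28, with the regiochemistry fixed by the order of the two additions.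

2. Step 13. The hydroalumination may lose its internal selectivity, the terminal C–H may be metalated instead, or the skipped enyne may isomerise under the aluminium reagent. Fallback, from 20 back to 22: syn bromoboration of the terminal alkyne with B-bromo-9-BBN (CH2Cl2, −78 → 0 °C, kept cold to spare the acetal) puts bromine on the internal carbon and gives the (Z)-2-bromoalkenyl-9-BBN F6, and protodeboronation with AcOH delivers 22.

3. Step 9. Protodestannylation by the acidic methanol may outrun transmetalation to palladium, or divalent palladium may engage the polyene. Fallback, from 16 back to 18, bypassing ester 17 and step 10: iododestannylation with I2 (CH2Cl2, 0 °C) gives with retention the (5R,6Z)-6-iodo alkenol F7, and Stille coupling with Bu3SnCH2OH (Pd(PPh3)4, dioxane, 80 °C) installs the hydroxymethyl group directly to give diol 18.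

**Further compounds**
F1 | step 16 | 4-hydroxy-2,3-diisopropoxycyclobut-2-en-1-one | CC(C)OC1=C(OC(C)C)C(O)C1=O
F2 | step 16 | 3-isopropoxycyclobut-3-ene-1,2-dione | CC(C)OC1=CC(=O)C1=O
F3 | step 16 | 4-alkenyl-3-isopropoxy-4-(trimethylsilyloxy)cyclobut-2-en-1-one (alkenyl as in 28) | CC(C)=CC[C@H]1OC(C)(C)OC\C1=C/CC/C(C)=C/CC/C(C)=C/CC(=C)C2(O[Si](C)(C)C)C(OC(C)C)=CC2=O
F4 | step 16 | 4-alkenyl-3-isopropoxy-1-methyl-4-(trimethylsilyloxy)cyclobut-2-en-1-ol (alkenyl as in 28) | CC(C)=CC[C@H]1OC(C)(C)OC\C1=C/CC/C(C)=C/CC/C(C)=C/CC(=C)C2(O[Si](C)(C)C)C(OC(C)C)=CC2(C)O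
F5 | step 16 | 4-alkenyl-3-methyl-4-(trimethylsilyloxy)cyclobut-2-en-1-one (trimethylsilyl ether of 28) | CC(C)=CC[C@H]1OC(C)(C)OC\C1=C/CC/C(C)=C/CC/C(C)=C/CC(=C)C2(O[Si](C)(C)C)C(C)=CC2=O
F6 | step 13 | (Z)-2-bromoalkenyl-9-borabicyclo[3.3.1]nonane from 20 (Br internal, B terminal, cis) | CC(C)=CC[C@H]1OC(C)(C)OC\C1=C/CC/C(C)=C/CC/C(C)=C/C/C(Br)=C/B1C2CCCC1CCC2
F7 | step 9 | (5R,6Z,10E,14E)-6-iodo-2,10,14-trimethyl-18-(triisopropylsilyl)octadeca-2,6,10,14-tetraen-17-yn-5-ol | CC(C)=CC[C@@H](O)/C(I)=C/CC/C(C)=C/CC/C(C)=C/CC#C[Si](C(C)C)(C(C)C)C(C)C
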